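**Plan**

- Retrosynthesis: after the protecting-group cuts (six O-benzyl groups, isopropenyl as masked acetyl), rings A and C are removed together by cutting C4a–C8a, C7–C8 and C6–C7. The open-chain precursor is then cut at C5–C7 (phosphonate sequence), C8–CH2 (acetylide alkylation by a ring-D benzylic bromide), O1–C8a (alkoxide plus dichloroacetylene), C2–C1′ (aryl Grignard on a Weinreb amide) and C3–C4 (glycolate allylation).
- Enabling feature: on ring A the ether oxygen O1 sits on C8a and the methylene to ring D on the neighbouring C8, and O1 is tied back to C4a by the ring-C carbons C2, C3 and C4. Opened up, this is an ynol ether O1–C8a≡C8–CH2Ar hanging four atoms from a ketene carbon (C4a); the remaining ring-A atoms C5, C6 and C7 are the 1-benzyloxyvinyl and carbonyl carbons of an α-diazo enone.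
- Forward order: ring-B chain (steps 1–8), ring D (steps 9–15), union through the ynol ether (16), chain end raised to the diazo enone (17–23), ring C then ring A closed in one operation (24), acetyl unveiled and benzyl ethers removed (25, 26).
- Stereochemistry: C3 (S) comes from an Evans glycolate allylation on the (R)-4-benzyl oxazolidinone. C2 (R) comes from chelation-controlled Zn(BH4)2 reduction of the α-benzyloxy aryl ketone (anti, the 2,3-trans relationship). Both centres lie on the tether and are not touched again.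

Key step: step 24

**Remarks**

- Pilosanol N is taken as drawn, (2R,3S), the 2,3-trans flavan-3-ol; flavan labels (O1, C2 … C8a, rings A–D) are used for the corresponding atoms of all precursors.
- ArB = 3,4-bis(benzyloxy)phenyl; ArD = 2,6-bis(benzyloxy)-4-methoxy-3-methyl-5-(prop-1-en-2-yl)phenyl; TBS = tert-butyldimethylsilyl.
- Alkoxides, enolates and the lithiated phosphonate are treated as ionised forms of numbered compounds; organometallic and neutral transient species carry their own numbers.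
- The 2-benzyloxy enone is built by phosphonate chemistry and not from metalated benzyl vinyl ether, because alkyllithium bases would be expected to attack the benzylic CH2 of that ether first.

**Route**

Step 1
Reactants: 1 (R)-4-benzyl-1,3-oxazolidin-2-one; 2 (benzyloxy)acetyl chloride
Product: 3 (R)-4-benzyl-3-[(benzyloxy)acetyl]-1,3-oxazolidin-2-one
Conditions: n-BuLi, THF, −78 °C; then 2, −78 → 0 °C
Reagents that add atoms: none
Why: N-acylation of the lithiated oxazolidinone by an acid chloride is the standard preparation of Evans glycolate imides and leaves the auxiliary centre untouched.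

Step 2
Reactants: 3 glycolate imide; 4 allyl iodide
Product: 5 (R)-4-benzyl-3-[(2S)-2-(benzyloxy)pent-4-enoyl]-1,3-oxazolidin-2-one
Conditions: NaN(SiMe3)2, THF, −78 °C; then 4, −78 → −45 °C
Reagents that add atoms: none
Why: Evans asymmetric alkylation of a glycolate imide: the chelated (Z)-sodium enolate should be allylated on the face away from the C4 benzyl group of the (R)-auxiliary, which sets the (S) centre that becomes C3.

Step 3
Reactants: 5 allylated imide
Product: 6 (2S)-2-(benzyloxy)-N-methoxy-N-methylpent-4-enamide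
Conditions: MeONHMe·HCl, AlMe3, CH2Cl2, 0 °C → rt
Reagents that add atoms: N,O-dimethylhydroxylamine hydrochloride, CNOC.Cl
Why: Weinreb transamination with the aluminium amide cleaves the exocyclic acyl–nitrogen bond without enolisation, so the α-benzyloxy centre should be kept while auxiliary 1 is released for recovery.

Step 4
Reactants: 6 Weinreb amide; 7 1,2-bis(benzyloxy)-4-bromobenzene
Product: 9 (2S)-2-(benzyloxy)-1-[3,4-bis(benzyloxy)phenyl]pent-4-en-1-one, via aryl Grignard reagent 8 (not isolated)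
Conditions: 7, Mg, THF, reflux; then 6, THF, 0 °C
Reagents that add atoms: none
Why: Weinreb ketone synthesis: the aryl Grignard adds once to give a stable chelated tetrahedral adduct, so neither over-addition nor epimerisation of the α-benzyloxy centre is expected.

Step 5
Reactants: 9 α-benzyloxy aryl ketone
Product: 10 (1R,2S)-2-(benzyloxy)-1-[3,4-bis(benzyloxy)phenyl]pent-4-en-1-ol
Conditions: Zn(BH4)2, Et2O, −20 → 0 °C
Reagents that add atoms: none
Why: Chelation-controlled (Cram chelate) hydride reduction: zinc bridges the carbonyl and α-benzyloxy oxygens and hydride enters past the small hydrogen, which should give the anti (1R,2S) alcohol, the future C2 with the 2,3-trans relationship.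

Step 6
Reactants: 10 homoallylic ether alcohol
Product: 12 (1R,2S)-2-(benzyloxy)-1-[3,4-bis(benzyloxy)phenyl]pentane-1,5-diol, via B-alkyl-9-BBN borane 11 (not isolated)
Conditions: 9-BBN (3 equiv), THF, 0 °C → rt; then NaOH, H2O2, 0 °C
Reagents that add atoms: hydrogen peroxide, OO
Why: Anti-Markovnikov hydroboration–oxidation of the terminal alkene gives the primary alcohol and touches neither stereocentre.

Step 7
Reactants: 12 diol
Product: 13 (1R,2S)-2-(benzyloxy)-1-[3,4-bis(benzyloxy)phenyl]-5-[(tert-butyldimethylsilyl)oxy]pentan-1-ol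
Conditions: TBSCl (1.05 equiv), imidazole, CH2Cl2, 0 °C
Reagents that add atoms: tert-butyldimethylsilyl chloride, CC(C)(C)[Si](C)(C)Cl
Why: Silylation should be selective for the primary hydroxyl over the hindered secondary benzylic one.

Step 8
Reactants: 13 silyl ether alcohol; 14 trichloroethylene
Product: 15 tert-butyl{[(4S,5R)-4-(benzyloxy)-5-ArB-5-{[(E)-1,2-dichloroethenyl]oxy}pentyl]oxy}dimethylsilane
Conditions: KH, THF, 0 °C; then 14, −50 °C → rt
Reagents that add atoms: none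
Why: Greene dichlorovinyl ether synthesis: the potassium alkoxide adds to dichloroacetylene formed in situ from trichloroethylene, and because the carbinol C–O bond is not broken C2 keeps its configuration.

Step 9
Reactants: 16 2,4,6-trihydroxytoluene
Product: 18 2,4,6-trihydroxy-3-methylbenzaldehyde, via aryl iminium salt 17 (not isolated)
Conditions: POCl3, DMF, EtOAc, 0 °C → rt; then H2O, 60 °C
Reagents that add atoms: N,N-dimethylformamide, CN(C)C=O; water, O
Why: Vilsmeier–Haack formylation of the phloroglucinol ring at one of its two equivalent free positions.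

Step 10
Reactants: 18 trihydroxy aldehyde
Product: 19 2,6-dihydroxy-4-methoxy-3-methylbenzaldehyde
Conditions: MeI (1.0 equiv), K2CO3 (1.0 equiv), acetone, rt
Reagents that add atoms: iodomethane, CI
Why: Williamson methylation should select the hydroxyl para to the formyl group, the only one not held in a hydrogen bond to the carbonyl and the most acidic.

Step 11
Reactants: 19 dihydroxy aldehyde
Product: 20 2,6-bis(benzyloxy)-4-methoxy-3-methylbenzaldehyde
Conditions: BnBr (2.5 equiv), K2CO3, DMF, 60 °C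
Reagents that add atoms: benzyl bromide, BrCc1ccccc1
Why: Williamson benzylation of the two chelated ortho hydroxyls under forcing conditions.

Step 12
Reactants: 20 bis(benzyl) aldehyde
Product: 21 2,6-bis(benzyloxy)-3-bromo-4-methoxy-5-methylbenzaldehyde
Conditions: NBS, MeCN, 0 °C → rt, dark
Reagents that add atoms: N-bromosuccinimide, O=C1CCC(=O)N1Br
Why: Electrophilic aromatic bromination at the single free ring position, which is ortho or para to all three alkoxy groups.

Step 13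
Reactants: 21 aryl bromide; 22 isopropenylboronic acid pinacol ester
Product: 23 2,6-bis(benzyloxy)-4-methoxy-3-methyl-5-(prop-1-en-2-yl)benzaldehyde
Conditions: Pd(OAc)2 (5 mol %), SPhos (10 mol %), K3PO4, toluene/H2O, 80 °C
Reagents that add atoms: none
Why: Suzuki–Miyaura coupling with a dialkylbiarylphosphine ligand suited to di-ortho-substituted electron-rich aryl bromides installs the isopropenyl group that masks the acetyl group.

Step 14
Reactants: 23 isopropenyl aldehyde
Product: 24 [2,6-bis(benzyloxy)-4-methoxy-3-methyl-5-(prop-1-en-2-yl)phenyl]methanol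
Conditions: NaBH4, THF/MeOH, 0 °C
Reagents that add atoms: none
Why: Borohydride reduction of the aldehyde, with no other reducible group present.

Step 15
Reactants: 24 ring-D benzylic alcohol
Product: 25 1,3-bis(benzyloxy)-2-(bromomethyl)-5-methoxy-4-methyl-6-(prop-1-en-2-yl)benzene
Conditions: CBr4, PPh3, CH2Cl2, −20 → 0 °C; used at once
Reagents that add atoms: carbon tetrabromide, BrC(Br)(Br)Br
Why: Appel bromination is neutral, so the isopropenyl group and the benzyl ethers should survive.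

Step 16
Reactants: 15 dichlorovinyl ether; 25 ring-D benzylic bromide
Product: 28 tert-butyl{[(4S,5R)-4-(benzyloxy)-5-ArB-5-[(3-ArD-prop-1-yn-1-yl)oxy]pentyl]oxy}dimethylsilane, via chloroethynyl ether 26 (not isolated), via lithium alkoxyacetylide 27 (not isolated)
Conditions: n-BuLi (2.3 equiv), THF, −78 → −40 °C; then 25, DMPU, −78 → −20 °C
Reagents that add atoms: none
Why: Greene ynol ether synthesis: dehydrochlorination and chlorine–lithium exchange give the lithium alkoxyacetylide, which should be C-alkylated (SN2) by the reactive benzylic bromide in the presence of a polar cosolvent.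

Step 17
Reactants: 28 silyl-protected ynol ether
Product: 29 (4S,5R)-4-(benzyloxy)-5-ArB-5-[(3-ArD-prop-1-yn-1-yl)oxy]pentan-1-ol
Conditions: Bu4NF, THF, 0 °C
Reagents that add atoms: none
Why: Fluoride desilylation is basic and should leave the acid-sensitive ynol ether intact.

Step 18
Reactants: 29 primary alcohol
Product: 30 (4S,5R)-4-(benzyloxy)-5-ArB-5-[(3-ArD-prop-1-yn-1-yl)oxy]pentanal
Conditions: Dess–Martin periodinane, NaHCO3, CH2Cl2, 0 °C → rt
Reagents that add atoms: none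
Why: Dess–Martin oxidation buffered with NaHCO3 stops at the aldehyde and avoids the acid that would hydrate the ynol ether.

Step 19
Reactants: 31 benzyl chloromethyl ether
Product: 32 diethyl [(benzyloxy)methyl]phosphonate
Conditions: P(OEt)3, neat, 130 °C
Reagents that add atoms: triethyl phosphite, CCOP(OCC)OCC
Why: Michaelis–Arbuzov reaction of a reactive α-chloro ether with a trialkyl phosphite.

Step 20
Reactants: 30 aldehyde; 32 α-benzyloxy phosphonate
Product: 33 diethyl [(5S,6R)-1,5-bis(benzyloxy)-6-ArB-6-[(3-ArD-prop-1-yn-1-yl)oxy]-2-hydroxyhexyl]phosphonate (mixture at C1 and C2)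
Conditions: 32, LiN(i-Pr)2, THF, −78 °C; then 30, −78 °C; cold aqueous quench
Reagents that add atoms: none
Why: Carbonyl addition of the lithiated α-alkoxy phosphonate stops at the β-hydroxy phosphonate at low temperature; the two new centres are unselective and are both destroyed in steps 21 and 22.

Step 21
Reactants: 33 β-hydroxy phosphonate
Product: 34 diethyl [(5S,6R)-1,5-bis(benzyloxy)-6-ArB-6-[(3-ArD-prop-1-yn-1-yl)oxy]-2-oxohexyl]phosphonate (C1 epimers)
Conditions: Dess–Martin periodinane, NaHCO3, CH2Cl2, 0 °C → rt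
Reagents that add atoms: none
Why: Buffered Dess–Martin oxidation of a β-hydroxy phosphonate to the β-keto phosphonate.

Step 22
Reactants: 34 β-keto phosphonate
Product: 35 (6S,7R)-2,6-bis(benzyloxy)-7-ArB-7-[(3-ArD-prop-1-yn-1-yl)oxy]hept-1-en-3-one
Conditions: aq. HCHO, K2CO3, THF, 0 °C → rt
Reagents that add atoms: formaldehyde, C=O
Why: Horner–Wadsworth–Emmons methylenation with formaldehyde under mild carbonate base converts the α-benzyloxy phosphonate carbon into the 1-benzyloxyvinyl group.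

Step 23
Reactants: 35 2-benzyloxy enone
Product: 37 (6S,7R)-2,6-bis(benzyloxy)-7-ArB-4-diazo-7-[(3-ArD-prop-1-yn-1-yl)oxy]hept-1-en-3-one, via trifluoroacetyl diketone 36 (not isolated)
Conditions: LiN(SiMe3)2, THF, −78 °C; CF3CO2CH2CF3, −78 °C; pH 7 buffer; then MsN3, Et3N, H2O, MeCN, rt
Reagents that add atoms: methanesulfonyl azide, CS(=O)(=O)N=[N+]=[N-]
Why: Danheiser detrifluoroacetylative diazo transfer: the only enolisable position of the enone is trifluoroacetylated, and the activated diketone then accepts the diazo group with loss of the trifluoroacetyl group.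

Step 24
Reactants: 37 α-diazo 2-benzyloxy enone tethered to the ynol ether
Product: 42 (2R,3S)-3,5-bis(benzyloxy)-2-ArB-8-(ArD-methyl)-3,4-dihydro-2H-chromen-7-ol, via vinylketene 38 (not isolated), via bicyclic cyclobutenone 39 (not isolated), via dienylketene 40 (not isolated), via cyclohexadienone 41 (not isolated)
Conditions: hν (medium-pressure Hg lamp, Pyrex filter), degassed ClCH2CH2Cl (0.005 M), 0 °C; then 80 °C in the dark
Reagents that add atoms: none
Why: Proposed new method: irradiation should expel N2 with 1,2-shift of the 1-benzyloxyvinyl group (photochemical Wolff rearrangement) to give vinylketene 38, whose C7=C4a bond adds to the tethered ynol ether in a [2+2] cycloaddition (C8 to C7, C8a to C4a); warming then opens cyclobutenone 39 by 4π electrocyclic cleavage of C4a–C7 to dienylketene 40, which closes by 6π electrocyclisation at C6–C7 and enolises to the phenol. The closest known reaction type is the intermolecular photochemical-Wolff form of the Danheiser benzannulation of α-diazo enones with alkoxy- or siloxyalkynes and ynamides; an intramolecular variant that also forms a heterocycle has no precedent. Ring C closes in the cycloaddition as the six-membered ring of a fused bicyclo[4.2.0] adduct (bond C4a–C8a, tether C4–C3–C2–O1), and ring A closes by the thermal 6π electrocyclisation of the dienylketene, whose ketene and vinyl arms are held cis because the C4a=C8a bond lies inside ring C. No stereocentre is created in the product (the quaternary C4a of 39 is transient), and C2 and C3 sit on the tether away from every bond that changes. The step needs the C7–C8/C4a–C8a regiochemistry, for which the ynol ether polarisation and the only unstrained tether geometry point the same way, and it needs Wolff migration and intramolecular capture to outrun 1,2-hydride shift from C4 and ketene dimerisation, which high dilution and irradiation at 0 °C (the heat-sensitive secondary ynol ether is consumed before the thermal stage) are meant to secure.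

Step 25
Reactants: 42 flavan phenol
Product: 44 1-[2,4-bis(benzyloxy)-3-{[(2R,3S)-3,5-bis(benzyloxy)-2-ArB-7-hydroxy-3,4-dihydro-2H-chromen-8-yl]methyl}-6-methoxy-5-methylphenyl]ethan-1-one, via vicinal diol 43 (not isolated)
Conditions: OsO4 (2 mol %), NaIO4 (4 equiv), 2,6-lutidine, dioxane/H2O, rt
Reagents that add atoms: osmium tetroxide (catalytic oxygen carrier), O=[Os](=O)(=O)=O; sodium periodate, [Na+].[O-]I(=O)(=O)=O
Why: Lemieux–Johnson cleavage of the only alkene gives the aryl methyl ketone; the ring-A phenol carries no ortho or para oxygen and should therefore resist periodate.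

Step 26
Reactants: 44 hexabenzyl ketone
Product: 45 pilosanol N
Conditions: H2 (1 atm), Pd(OH)2/C, THF/MeOH, rt
Reagents that add atoms: none
Why: Catalytic hydrogenolysis of the six benzyl ethers; the C2–O1 bond and the chelated aryl ketone are expected to survive as they do in debenzylations of benzylated catechins and acylphloroglucinols.

**Compound list**

1 | (R)-4-benzyl-1,3-oxazolidin-2-one | O=C1N[C@H](Cc2ccccc2)CO1 | starting material
2 | (benzyloxy)acetyl chloride | O=C(Cl)COCc1ccccc1 | starting material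
3 | (R)-4-benzyl-3-[(benzyloxy)acetyl]-1,3-oxazolidin-2-one | O=C(COCc1ccccc1)N1[C@H](Cc2ccccc2)COC1=O | intermediate
4 | allyl iodide | C=CCI | starting material
5 | (R)-4-benzyl-3-[(2S)-2-(benzyloxy)pent-4-enoyl]-1,3-oxazolidin-2-one | C=CC[C@H](OCc1ccccc1)C(=O)N1[C@H](Cc2ccccc2)COC1=O | intermediate
6 | (2S)-2-(benzyloxy)-N-methoxy-N-methylpent-4-enamide | C=CC[C@H](OCc1ccccc1)C(=O)N(C)OC | intermediate
7 | 1,2-bis(benzyloxy)-4-bromobenzene | Brc1ccc(OCc2ccccc2)c(OCc2ccccc2)c1 | starting material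
8 | [3,4-bis(benzyloxy)phenyl]magnesium bromide | Br[Mg]c1ccc(OCc2ccccc2)c(OCc2ccccc2)c1 | intermediate (not isolated)
9 | (2S)-2-(benzyloxy)-1-[3,4-bis(benzyloxy)phenyl]pent-4-en-1-one | C=CC[C@H](OCc1ccccc1)C(=O)c1ccc(OCc2ccccc2)c(OCc2ccccc2)c1 | intermediate
10 | (1R,2S)-2-(benzyloxy)-1-[3,4-bis(benzyloxy)phenyl]pent-4-en-1-ol | C=CC[C@H](OCc1ccccc1)[C@H](O)c1ccc(OCc2ccccc2)c(OCc2ccccc2)c1 | intermediate
11 | 9-[(4S,5R)-4-(benzyloxy)-5-ArB-5-hydroxypentyl]-9-borabicyclo[3.3.1]nonane | B1(CCC[C@H](OCc2ccccc2)[C@H](O)c2ccc(OCc3ccccc3)c(OCc3ccccc3)c2)C2CCCC1CCC2 | intermediate (not isolated)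
12 | (1R,2S)-2-(benzyloxy)-1-[3,4-bis(benzyloxy)phenyl]pentane-1,5-diol | OCCC[C@H](OCc1ccccc1)[C@H](O)c1ccc(OCc2ccccc2)c(OCc2ccccc2)c1 | intermediate
13 | (1R,2S)-2-(benzyloxy)-1-[3,4-bis(benzyloxy)phenyl]-5-[(tert-butyldimethylsilyl)oxy]pentan-1-ol | CC(C)(C)[Si](C)(C)OCCC[C@H](OCc1ccccc1)[C@H](O)c1ccc(OCc2ccccc2)c(OCc2ccccc2)c1 | intermediate
14 | trichloroethylene | ClC=C(Cl)Cl | starting material
15 | tert-butyl{[(4S,5R)-4-(benzyloxy)-5-ArB-5-{[(E)-1,2-dichloroethenyl]oxy}pentyl]oxy}dimethylsilane | Cl/C=C(/Cl)O[C@H](c1ccc(OCc2ccccc2)c(OCc2ccccc2)c1)[C@H](CCCO[Si](C)(C)C(C)(C)C)OCc1ccccc1 | intermediate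
16 | 2,4,6-trihydroxytoluene | Cc1c(O)cc(O)cc1O | starting material
17 | dimethyl[(2,4,6-trihydroxy-3-methylphenyl)methylidene]ammonium chloride | C[N+](C)=Cc1c(O)cc(O)c(C)c1O.[Cl-] | intermediate (not isolated)
18 | 2,4,6-trihydroxy-3-methylbenzaldehyde | O=Cc1c(O)cc(O)c(C)c1O | intermediate
19 | 2,6-dihydroxy-4-methoxy-3-methylbenzaldehyde | O=Cc1c(O)cc(OC)c(C)c1O | intermediate
20 | 2,6-bis(benzyloxy)-4-methoxy-3-methylbenzaldehyde | O=Cc1c(OCc2ccccc2)cc(OC)c(C)c1OCc1ccccc1 | intermediate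
21 | 2,6-bis(benzyloxy)-3-bromo-4-methoxy-5-methylbenzaldehyde | O=Cc1c(OCc2ccccc2)c(Br)c(OC)c(C)c1OCc1ccccc1 | intermediate
22 | isopropenylboronic acid pinacol ester | C=C(C)B1OC(C)(C)C(C)(C)O1 | starting material
23 | 2,6-bis(benzyloxy)-4-methoxy-3-methyl-5-(prop-1-en-2-yl)benzaldehyde | O=Cc1c(OCc2ccccc2)c(C(C)=C)c(OC)c(C)c1OCc1ccccc1 | intermediate
24 | [2,6-bis(benzyloxy)-4-methoxy-3-methyl-5-(prop-1-en-2-yl)phenyl]methanol | OCc1c(OCc2ccccc2)c(C)c(OC)c(C(C)=C)c1OCc1ccccc1 | intermediate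
25 | 1,3-bis(benzyloxy)-2-(bromomethyl)-5-methoxy-4-methyl-6-(prop-1-en-2-yl)benzene | BrCc1c(OCc2ccccc2)c(C)c(OC)c(C(C)=C)c1OCc1ccccc1 | intermediate
26 | tert-butyl{[(4S,5R)-4-(benzyloxy)-5-ArB-5-[(chloroethynyl)oxy]pentyl]oxy}dimethylsilane | CC(C)(C)[Si](C)(C)OCCC[C@H](OCc1ccccc1)[C@H](OC#CCl)c1ccc(OCc2ccccc2)c(OCc2ccccc2)c1 | intermediate (not isolated)
27 | ({[(1R,2S)-2-(benzyloxy)-1-ArB-5-(TBS-oxy)pentyl]oxy}ethynyl)lithium | CC(C)(C)[Si](C)(C)OCCC[C@H](OCc1ccccc1)[C@H](OC#C[Li])c1ccc(OCc2ccccc2)c(OCc2ccccc2)c1 | intermediate (not isolated)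
28 | tert-butyl{[(4S,5R)-4-(benzyloxy)-5-ArB-5-[(3-ArD-prop-1-yn-1-yl)oxy]pentyl]oxy}dimethylsilane | CC(C)(C)[Si](C)(C)OCCC[C@H](OCc1ccccc1)[C@H](OC#CCc1c(OCc2ccccc2)c(C)c(OC)c(C(C)=C)c1OCc1ccccc1)c1ccc(OCc2ccccc2)c(OCc2ccccc2)c1 | intermediate
29 | (4S,5R)-4-(benzyloxy)-5-ArB-5-[(3-ArD-prop-1-yn-1-yl)oxy]pentan-1-ol | OCCC[C@H](OCc1ccccc1)[C@H](OC#CCc1c(OCc2ccccc2)c(C)c(OC)c(C(C)=C)c1OCc1ccccc1)c1ccc(OCc2ccccc2)c(OCc2ccccc2)c1 | intermediate
30 | (4S,5R)-4-(benzyloxy)-5-ArB-5-[(3-ArD-prop-1-yn-1-yl)oxy]pentanal | O=CCC[C@H](OCc1ccccc1)[C@H](OC#CCc1c(OCc2ccccc2)c(C)c(OC)c(C(C)=C)c1OCc1ccccc1)c1ccc(OCc2ccccc2)c(OCc2ccccc2)c1 | intermediate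
31 | benzyl chloromethyl ether | ClCOCc1ccccc1 | starting material
32 | diethyl [(benzyloxy)methyl]phosphonate | CCOP(=O)(OCC)COCc1ccccc1 | intermediate
33 | diethyl [(5S,6R)-1,5-bis(benzyloxy)-6-ArB-6-[(3-ArD-prop-1-yn-1-yl)oxy]-2-hydroxyhexyl]phosphonate | CCOP(=O)(OCC)C(OCc1ccccc1)C(O)CC[C@H](OCc1ccccc1)[C@H](OC#CCc1c(OCc2ccccc2)c(C)c(OC)c(C(C)=C)c1OCc1ccccc1)c1ccc(OCc2ccccc2)c(OCc2ccccc2)c1 | intermediate
34 | diethyl [(5S,6R)-1,5-bis(benzyloxy)-6-ArB-6-[(3-ArD-prop-1-yn-1-yl)oxy]-2-oxohexyl]phosphonate | CCOP(=O)(OCC)C(OCc1ccccc1)C(=O)CC[C@H](OCc1ccccc1)[C@H](OC#CCc1c(OCc2ccccc2)c(C)c(OC)c(C(C)=C)c1OCc1ccccc1)c1ccc(OCc2ccccc2)c(OCc2ccccc2)c1 | intermediate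
35 | (6S,7R)-2,6-bis(benzyloxy)-7-ArB-7-[(3-ArD-prop-1-yn-1-yl)oxy]hept-1-en-3-one | C=C(OCc1ccccc1)C(=O)CC[C@H](OCc1ccccc1)[C@H](OC#CCc1c(OCc2ccccc2)c(C)c(OC)c(C(C)=C)c1OCc1ccccc1)c1ccc(OCc2ccccc2)c(OCc2ccccc2)c1 | intermediate
36 | (6S,7R)-2,6-bis(benzyloxy)-7-ArB-7-[(3-ArD-prop-1-yn-1-yl)oxy]-4-(trifluoroacetyl)hept-1-en-3-one | C=C(OCc1ccccc1)C(=O)C(C(=O)C(F)(F)F)C[C@H](OCc1ccccc1)[C@H](OC#CCc1c(OCc2ccccc2)c(C)c(OC)c(C(C)=C)c1OCc1ccccc1)c1ccc(OCc2ccccc2)c(OCc2ccccc2)c1 | intermediate (not isolated)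
37 | (6S,7R)-2,6-bis(benzyloxy)-7-ArB-4-diazo-7-[(3-ArD-prop-1-yn-1-yl)oxy]hept-1-en-3-one | C=C(OCc1ccccc1)C(=O)C(=[N+]=[N-])C[C@H](OCc1ccccc1)[C@H](OC#CCc1c(OCc2ccccc2)c(C)c(OC)c(C(C)=C)c1OCc1ccccc1)c1ccc(OCc2ccccc2)c(OCc2ccccc2)c1 | intermediate
38 | (4S,5R)-4-(benzyloxy)-5-ArB-2-[1-(benzyloxy)ethenyl]-5-[(3-ArD-prop-1-yn-1-yl)oxy]pent-1-en-1-one | C=C(OCc1ccccc1)C(=C=O)C[C@H](OCc1ccccc1)[C@H](OC#CCc1c(OCc2ccccc2)c(C)c(OC)c(C(C)=C)c1OCc1ccccc1)c1ccc(OCc2ccccc2)c(OCc2ccccc2)c1 | intermediate (not isolated)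
39 | (3R,4S)-4-(benzyloxy)-3-ArB-6-[1-(benzyloxy)ethenyl]-8-(ArD-methyl)-2-oxabicyclo[4.2.0]oct-1(8)-en-7-one (both C6 epimers) | C=C(OCc1ccccc1)C12C[C@H](OCc3ccccc3)[C@@H](c3ccc(OCc4ccccc4)c(OCc4ccccc4)c3)OC1=C(Cc1c(OCc3ccccc3)c(C)c(OC)c(C(C)=C)c1OCc1ccccc1)C2=O | intermediate (not isolated)
40 | 2-[(2R,3S)-3-(benzyloxy)-2-ArB-5-[1-(benzyloxy)ethenyl]-3,4-dihydro-2H-pyran-6-yl]-3-ArD-prop-1-en-1-one | C=C(OCc1ccccc1)C1=C(C(Cc2c(OCc3ccccc3)c(C)c(OC)c(C(C)=C)c2OCc2ccccc2)=C=O)O[C@H](c2ccc(OCc3ccccc3)c(OCc3ccccc3)c2)[C@@H](OCc2ccccc2)C1 | intermediate (not isolated)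
41 | (2R,3S)-3,5-bis(benzyloxy)-2-ArB-8-(ArD-methyl)-3,4-dihydro-2H-chromen-7(6H)-one | O=C1CC(OCc2ccccc2)=C2C[C@H](OCc3ccccc3)[C@@H](c3ccc(OCc4ccccc4)c(OCc4ccccc4)c3)OC2=C1Cc1c(OCc2ccccc2)c(C)c(OC)c(C(C)=C)c1OCc1ccccc1 | intermediate (not isolated)
42 | (2R,3S)-3,5-bis(benzyloxy)-2-ArB-8-(ArD-methyl)-3,4-dihydro-2H-chromen-7-ol | Oc1cc(OCc2ccccc2)c2C[C@H](OCc3ccccc3)[C@@H](c3ccc(OCc4ccccc4)c(OCc4ccccc4)c3)Oc2c1Cc1c(OCc2ccccc2)c(C)c(OC)c(C(C)=C)c1OCc1ccccc1 | intermediate
43 | 2-[2,4-bis(benzyloxy)-3-{[(2R,3S)-3,5-bis(benzyloxy)-2-ArB-7-hydroxy-3,4-dihydro-2H-chromen-8-yl]methyl}-6-methoxy-5-methylphenyl]propane-1,2-diol (both carbinol epimers) | Oc1cc(OCc2ccccc2)c2C[C@H](OCc3ccccc3)[C@@H](c3ccc(OCc4ccccc4)c(OCc4ccccc4)c3)Oc2c1Cc1c(OCc2ccccc2)c(C)c(OC)c(C(C)(O)CO)c1OCc1ccccc1 | intermediate (not isolated)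
44 | 1-[2,4-bis(benzyloxy)-3-{[(2R,3S)-3,5-bis(benzyloxy)-2-ArB-7-hydroxy-3,4-dihydro-2H-chromen-8-yl]methyl}-6-methoxy-5-methylphenyl]ethan-1-one | Oc1cc(OCc2ccccc2)c2C[C@H](OCc3ccccc3)[C@@H](c3ccc(OCc4ccccc4)c(OCc4ccccc4)c3)Oc2c1Cc1c(OCc2ccccc2)c(C)c(OC)c(C(C)=O)c1OCc1ccccc1 | intermediate
45 | pilosanol N, 1-[3-{[(2R,3S)-2-(3,4-dihydroxyphenyl)-3,5,7-trihydroxy-3,4-dihydro-2H-chromen-8-yl]methyl}-2,4-dihydroxy-6-methoxy-5-methylphenyl]ethan-1-one | COc1c(C)c(O)c(Cc2c(O)cc(O)c3c2O[C@H](c2ccc(O)c(O)c2)[C@@H](O)C3)c(O)c1C(C)=O | target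

**Step count and risks**

Total: 26 steps. Longest linear sequence: 18 steps (steps 1–8, 16–18, 20–26).

Step 24 (the new cascade). The photogenerated carbene or ketene may be diverted: 1,2-hydride shift from C4, ketene dimerisation or capture by traces of water could outrun the intramolecular cycloaddition, and the benzylic secondary ynol ether may rearrange or fragment thermally before it is consumed. The fallback uses known chemistry, sets out from ring-D alcohol 24 and rejoins the route at its last compound 45. Commercial (+)-catechin would be benzylated at its four phenols (BnBr, K2CO3, DMF) to 5,7,3′,4′-tetra-O-benzylcatechin F1. Friedel–Crafts alkylation of F1 at C8 by the trialkoxybenzyl cation from 24 (catalytic TMSOTf, CH2Cl2, −78 °C; the C8-selective bond construction known from 4→8 procyanidin couplings) should give (2R,3S)-5,7-bis(benzyloxy)-2-ArB-8-(ArD-methyl)-3,4-dihydro-2H-chromen-3-ol F2. Lemieux–Johnson cleavage (OsO4 cat., NaIO4, 2,6-lutidine) would give the corresponding aryl methyl ketone F3, and hydrogenolysis of its six benzyl ethers (H2, Pd(OH)2/C) would give 45.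

Step 16 (acetylide alkylation). Ionisation and decomposition of the very electron-rich, doubly ortho-substituted benzylic bromide, or loss of the lithium alkoxyacetylide, may be faster than SN2 C-alkylation. The fallback sets out from 15 and returns at 28. Acetylide 27 is generated as before and transmetalated with ZnCl2 to the alkynylzinc chloride F4. F4 is then joined to bromide 25 by Negishi cross-coupling with Pd(PPh3)4 (zerovalent palladium) in THF at rt, so that the C8–CH2 bond forms by reductive elimination at palladium and not by displacement.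

Step 23 (diazo transfer on the vinyl ketone). Conjugate addition of the amide base or of the enolate to the unhindered vinyl ketone, with oligomerisation, may compete with C-trifluoroacetylation. The fallback sets out from 34 and returns at 37 by forming the vinyl group last. The 1,3-dianion of 34 (LiN(i-Pr)2, 2.2 equiv, THF, −78 °C) would be trifluoroacetylated at the α′ carbon with CF3CO2CH2CF3 to the trifluoroacetyl keto phosphonate F5 (not isolated). Diazo transfer (MsN3, Et3N, H2O, MeCN) would give the α′-diazo β-keto phosphonate F6, and Horner–Wadsworth–Emmons methylenation of F6 (aq. HCHO, K2CO3) would then give 37.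

Further compounds
F1 | step 24 | (2R,3S)-5,7-bis(benzyloxy)-2-[3,4-bis(benzyloxy)phenyl]-3,4-dihydro-2H-chromen-3-ol (5,7,3′,4′-tetra-O-benzylcatechin) | O[C@H]1Cc2c(OCc3ccccc3)cc(OCc3ccccc3)cc2O[C@@H]1c1ccc(OCc2ccccc2)c(OCc2ccccc2)c1
F2 | step 24 | (2R,3S)-5,7-bis(benzyloxy)-2-ArB-8-(ArD-methyl)-3,4-dihydro-2H-chromen-3-ol | O[C@H]1Cc2c(OCc3ccccc3)cc(OCc3ccccc3)c(Cc3c(OCc4ccccc4)c(C)c(OC)c(C(C)=C)c3OCc3ccccc3)c2O[C@@H]1c1ccc(OCc2ccccc2)c(OCc2ccccc2)c1
F3 | step 24 | 1-[2,4-bis(benzyloxy)-3-{[(2R,3S)-5,7-bis(benzyloxy)-2-ArB-3-hydroxy-3,4-dihydro-2H-chromen-8-yl]methyl}-6-methoxy-5-methylphenyl]ethan-1-one | O[C@H]1Cc2c(OCc3ccccc3)cc(OCc3ccccc3)c(Cc3c(OCc4ccccc4)c(C)c(OC)c(C(C)=O)c3OCc3ccccc3)c2O[C@@H]1c1ccc(OCc2ccccc2)c(OCc2ccccc2)c1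
F4 | step 16 | chloro({[(1R,2S)-2-(benzyloxy)-1-ArB-5-(TBS-oxy)pentyl]oxy}ethynyl)zinc | CC(C)(C)[Si](C)(C)OCCC[C@H](OCc1ccccc1)[C@H](OC#C[Zn]Cl)c1ccc(OCc2ccccc2)c(OCc2ccccc2)c1
F5 | step 23 | diethyl [(5S,6R)-1,5-bis(benzyloxy)-6-ArB-6-[(3-ArD-prop-1-yn-1-yl)oxy]-2-oxo-3-(trifluoroacetyl)hexyl]phosphonate | CCOP(=O)(OCC)C(OCc1ccccc1)C(=O)C(C(=O)C(F)(F)F)C[C@H](OCc1ccccc1)[C@H](OC#CCc1c(OCc2ccccc2)c(C)c(OC)c(C(C)=C)c1OCc1ccccc1)c1ccc(OCc2ccccc2)c(OCc2ccccc2)c1
F6 | step 23 | diethyl [(5S,6R)-1,5-bis(benzyloxy)-6-ArB-3-diazo-6-[(3-ArD-prop-1-yn-1-yl)oxy]-2-oxohexyl]phosphonate | CCOP(=O)(OCC)C(OCc1ccccc1)C(=O)C(=[N+]=[N-])C[C@H](OCc1ccccc1)[C@H](OC#CCc1c(OCc2ccccc2)c(C)c(OC)c(C(C)=C)c1OCc1ccccc1)c1ccc(OCc2ccccc2)c(OCc2ccccc2)c1
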